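A leftover of starting material stays in birch, ash and alder and does not move. The starting-material readings of each run show no steady trend, so you can replace each curve by its mean: 9.20%, 6.68% and 2.84% of the charge, each good to about 0.22 percentage points.

| flask | starting material | coupling partner | remark | time |
|---|---|---|---|---|
| birch | 0.15 M | 0.75 M | run made earlier |  |
| ash | 0.22 M | 0.75 M | run made earlier |  |
| alder | 0.30 M | 1.5 M | run made earlier |  |
| flask | 0.30 M | 0.750 M |  | 30 h |

| run | time / h | starting material / % | target / % | isomer of the product / % |
|---|---|---|---|---|
| birch | 8.00 | 9.1 | 61.2 | 28.5 |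
| birch | 15.0 | 9.5 | 61.4 | 29.3 |
| birch | 20.0 | 8.7 | 61.6 | 29.6 |
| birch | 30.0 | 9.7 | 61.0 | 29.6 |
| birch | 40.0 | 9.0 | 62.1 | 29.9 |
| ash | 3.00 | 6.6 | 73.7 | 20.4 |
| ash | 10.0 | 6.9 | 74.3 | 19.0 |
| ash | 15.0 | 6.6 | 71.5 | 19.8 |
| ash | 25.0 | 6.1 | 71.3 | 19.9 |
| ash | 40.0 | 7.2 | 72.7 | 20.4 |
| alder | 3.00 | 2.6 | 82.9 | 14.0 |
| alder | 5.00 | 3.2 | 83.9 | 14.1 |
| alder | 10.0 | 3.3 | 83.2 | 14.6 |
| alder | 20.0 | 3.3 | 83.0 | 14.8 |
| alder | 40.0 | 1.8 | 83.0 | 14.6 |

(scatter of a reading: 0.5 percentage points)

1. which holds at 30 h: what has brought the reaction to rest, or that it has not come to rest (forward and back rates have come level / all of the starting material has reacted / the coupling partner has run out first / it is still moving)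
2. part of the starting material gone at 30 h
3. the target standing at 30 h, as a percentage of the starting material charged
4. the isomer of the product standing at 30 h, as a percentage of the starting material charged
5. amount of target if the flask were left three thousand times as long, in percent of the starting material charged

- the earlier runs were read with a standard deviation of 0.5 percentage points
- a reading or a percentage of target counts all its forms, free or not
- the reaction counts as stopped when no species that holds the starting material changes by six tenths of a point or more over the second half of the time

Call the leftover a, and let b be the partner charge less the starting material gone, in whatever form that partner now stands. Take the forward rate as proportional to a·b. Then the leftover product Q, the mean of a·b at rest and so the forward rate there per unit of rate constant, is 0.00847 M^2 in birch, 0.00800 M^2 in ash and 0.0103 M^2 in alder, with mean 0.00892 M^2. At 40.0 h alder reads 2.67 times birch's target, yet its Q is 1.22 times birch's.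

Your flask has ash's partner charge, so it starts at ash's pace per unit of starting material, and ash's starting material already read flat at 3.00 h, well before 30 h. Setting a(a + 0.450 M) = Q puts the flask's leftover at 0.0190 M. The fall in a therefore slows the forward rate 15.8-fold, more than the 1.60-fold fall in b, together 25.3-fold. My reckoning is 93.7% gone; Q from alder and from ash gives 92.7% and 94.3%.

The forecast calls this “a balance rather than exhaustion”: forward and back rates have come level, 93.7% gone, 79.1% target, 14.6% isomer, and 79.1% after the long wait.

The flask gives this: forward and back rates have come level, with 93.9% gone. Its target stands at 79.3%, and at 79.3% after the long wait. Its isomer of the product stands at 14.6%.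

    starting material + coupling partner ⇌ target (K = 4.35 M⁻¹, k = 0.101 M⁻¹ min⁻¹)
    crystals ⇌ target, rate k2*(cs2 - [target]) while solid is left; crystals form when [target] > cs2 (solubility = 30.0 mM, k = 24.7 min⁻¹)
    target ⇌ isomer of the product (K = 1.46, k = 2.33 min⁻¹)
    coupling partner ⇌ dormant form (K = 0.239, k = 0.176 min⁻¹)

At 30.0 h crystals, counted in the target, hold 69.3% of the charge. The flask's own Q from that conversion is 0.00854 M^2, between ash and alder. Carry the mean Q to the neighbouring flask with 0.45 M of coupling partner: a(a + 0.150 M) = Q leaves 15.2% of the charge, and that flask stands at 14.7%.

The data come from a simulation with constants of no real substance, and the scatter is random.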